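The data are calculated for an exercise; scatter was added.

| setting | Wednesday's | Thursday's | flask |
|---|---|---|---|
| substrate | 1 M | 2 M | 2.0 M |
| gas phase | 120 mM (held) | 120 mM (held) | 120 mM (held) |
| catalyst | 10 mM | 5 mM | 10 mM |
| remark | run made earlier | run made earlier |  |
| time |  |  | 20 min |

| run | time / min | product / % | substrate / % |
|---|---|---|---|
| Wednesday's | 2.50 | 13 | 57 |
| Wednesday's | 8.00 | 25 | 26 |
| Wednesday's | 12.0 | 33 | 14 |
| Wednesday's | 20.0 | 36 | 8 |
| Thursday's | 1.50 | 4 | 58 |
| Thursday's | 4.00 | 7 | 36 |
| Thursday's | 8.00 | 9 | 19 |
| Thursday's | 20.0 | 20 | 6 |

(readings scatter by 1.5 percentage points)

- amber: doubling the amount of catalyst, all else as stated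
- blue: doubling the saturation concentration of gas phase, all else as stated
- ochre: doubling the transfer coefficient of the gas phase, all else as stated

* product at 20 min, in percent of the substrate charged
* the change that raises the amount of product at 20 min, in percent of the substrate charged most ("none" if none brings more than 2 percentage points) (amber / blue / ochre / none)
* amount of product at 20 min, in percent of the substrate charged, after ochre

- the earlier runs were read with a standard deviation of 1.5 percentage points
- at the start none of the gas phase is in solution

Take Wednesday's first reading and ask where the lost substrate went: of the 43.0% lost, 13% is product, a share of 30.2%. But Thursday's flask, with half the catalyst, is down to 19% of its charge at 8.00 min, so suppose two routes: a catalyst route that goes with the substrate, and one that ignores the catalyst and goes with the substrate squared. Product's share of the substrate lost is then crossover/(crossover + substrate). At Wednesday's mean substrate of 0.785 M, this reads 0.340 M: the crossover concentration, the substrate level at which the two routes take substrate equally fast. Thursday's first reading gives 0.166 M, half of Wednesday's reading, which is what a crossover that goes with the catalyst gives.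

Summing the share gives product = crossover × ln[(crossover + substrate charged)/(crossover + substrate left)]. Our flask has Wednesday's catalyst and Thursday's charge, so take Thursday's 6% as substrate left: you get 27.7%. Doubling the crossover for amber, with the same substrate left, adds 13 percentage points. Both runs held the gas phase at 120 mM, so this reckoning gives no number for blue or ochre.

The forecast gave 26%, 29% after ochre, and blue: “Saturation doubles the rate exactly, even under transfer limitation, whereas catalyst falls short, so blue wins.”

The flask gives 27.9%, and 28.0% after ochre. The best change is amber, worth 16 points against 2.2 points for blue. In the flask at 20.0 min the idle complex, an off-cycle form, holds 80.7% of the catalyst. With the flask's 4.34% of substrate left, Wednesday's crossover gives 28.9% of product.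

    gas phase ⇌ dissolved gas, rate k1*(csat - [dissolved gas]) (kL = 0.511 s⁻¹)
    substrate + dissolved gas + catalyst → catalyst + product (k = 5.07 M⁻² s⁻¹)
    dissolved gas + catalyst ⇌ idle complex, settled at all times (K = 35.0 M⁻¹)
    dissolved gas → decomposed reagent (k = 0.00164 s⁻¹)
    2 substrate → homo dimer (k = 0.00181 M⁻¹ s⁻¹)

The neighbour flask with 0.0025 M of catalyst has a quarter of ours, so its crossover scales to 0.0850 M, and its 8.46% of substrate left gives 8.95% of product. The computed product there stands at 8.53%.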